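The constants of this catalyst are hidden, but the two earlier runs show that product starts slowly and then rises roughly as the square of the time.

| setting | east | south | flask |
|---|---|---|---|
| starting material | 0.050 M | 0.050 M | 0.050 M |
| precatalyst | 12 µM | 19 µM | 25 µM |
| remark | run made earlier | run made earlier |  |
| time |  |  | 2.5 h |

- east (time / h: product / %): 0.833: 1.0; 1.50: 1.2; 2.50: 3.8; 3.00: 6.1
- south (time / h: product / %): 0.417: 0; 1.00: 1.3; 2.00: 5.1; 3.00: 9.8

(standard deviation of a reading: 0.3 percentage points)

- the earlier runs were read with a standard deviation of 0.3 percentage points

1. amount of product in percent of the starting material charged, at 15 min, 50 min and 2.5 h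

What can be read from these runs is the flask-equivalent product, a reading scaled in proportion to the precatalyst charged and to the square of the time until it stands for the flask at 2.5 h, which from the south run at 3.00 h is 8.95 %. Scaled back to the east charge at 3.00 h, this value gives 6.19 %, beside the east reading of 6.1 %. Two other readings give a wide bracket for the estimate: the east run at 2.50 h gives 7.92 % from below and the south run at 2.00 h gives 10.5 % from above.

The bracket tightens on the south reading at 3.00 h, the largest of the readings: two standard deviations either way put the estimate between 8.41 % and 9.50 %. My own reckoning by the square of the time gives 0.0895 %, 0.995 % and 8.95 %.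

The forecast, judging that “the active catalyst seems to build up from the precatalyst”, gives 0.1 %, 1.1 % and 10 %; its last value is higher than my 8.95 %, inside the wide bracket and above the tight one.

The flask gives 0.124 %, 1.28 % and 9.23 %, within the forecast's tolerance, and the last value stands inside the tight bracket.

    starting material + enzyme ⇌ complex (K = 27.0 /M, k = 5400 /M/min)
    precatalyst → enzyme (k = 0.00580 /min)
    complex ⇌ enzyme + product (K = 0.0610 M, k = 6.90 /min)

Complex in the flask has a half-life of 0.10 min by the forward step alone at 1.67 h, far shorter than the 2.0 h of precatalyst by its path to enzyme at 2.50 h, and at 2.50 h the catalyst charged stands as 41.9 % precatalyst, 31.5 % complex and 26.6 % enzyme. The flask-equivalent 8.95 % lies 0.28 points below the flask at 2.5 h, and carried by the square of the time to 25.0 h it gives 895 % of the charge, where the flask holds 62.0 % product.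

(The runs stem from a simulated flask with made-up constants.)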